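**Retrosynthetic overview**

- The target is (2S)-4′,7-dihydroxyflavan joined 2,4-trans through C4 to C8 of (−)-epigallocatechin; the last step is hydrogenolysis of seven benzyl ethers.
- Key disconnection: the pyran ring of the upper flavan is opened at C3–C4 and O1–C8a, and the interflavan C4–C8′ bond is cut in the same operation. This gives three pieces: a B-ring carbinol that is a C3 carbanion and an O1 alkoxide at once, 4-(benzyloxy)-2-fluorobenzaldehyde (C4 and the A ring), and penta-O-benzyl-epigallocatechin.
- Enabling feature: in the upper pyran ring O1–C2–C3–C4 is a 1,3-oxygenated propane once C4 is written as a carbinol. C8a is the A-ring carbon ortho to the C4-bearing carbon C4a, so an ortho-fluorine can be displaced by O1. C4 is benzylic and C4a is para to the A-ring 7-oxygen, so the carbinol can be ionised and arylated.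
- Ring formation: only the upper pyran ring is built (C3–C4 first, then O1–C8a closure); all other rings are bought.
- Stereocentres: C2 from a CBS reduction, C4 from trans-selective capture of the flavan-4-yl cation, the lower unit from epigallocatechin.

Key step: step 4

Remark: all phenols are carried as benzyl ethers and 2-bromo-1-[4-(benzyloxy)phenyl]ethan-1-one is taken as purchased; it is assumed that the lithium alkoxide of the bromohydrin does not close to the epoxide at −78 °C in the minutes before reductive lithiation.

**Step 1**
Reactants: 1 2-fluoro-4-hydroxybenzaldehyde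
Product: 2 4-(benzyloxy)-2-fluorobenzaldehyde
Conditions: BnBr, K2CO3, DMF, rt
Reagents that add atoms: benzyl bromide, BrCc1ccccc1
Why: Williamson O-benzylation of the only phenol; the aldehyde and the aryl fluoride should be inert to carbonate at room temperature.

**Step 2**
Reactants: 3 2-bromo-1-[4-(benzyloxy)phenyl]ethan-1-one
Product: 4 (R)-2-bromo-1-[4-(benzyloxy)phenyl]ethan-1-ol
Conditions: (R)-2-methyl-CBS-oxazaborolidine (cat.), BH3·SMe2, THF, 0 °C; MeOH quench
Reagents that add atoms: none
Why: Corey–Bakshi–Shibata reduction, in which the (R)-oxazaborolidine–borane complex should deliver hydride to the face that places aryl as the large and CH2Br as the small group, setting the carbinol centre as R (the future C2 of the upper flavan).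

**Step 3**
Reactants: 5 (−)-epigallocatechin
Product: 6 5,7,3′,4′,5′-penta-O-benzyl-(−)-epigallocatechin
Conditions: BnBr, K2CO3, DMF, argon, 0 °C to rt
Reagents that add atoms: benzyl bromide, BrCc1ccccc1
Why: Williamson benzylation under carbonate base should alkylate the five phenols and leave the secondary 3-OH free; the C2 and C3 stereocentres are not touched.

**Step 4**
Reactants: 4 (R)-2-bromo-1-[4-(benzyloxy)phenyl]ethan-1-ol; 2 4-(benzyloxy)-2-fluorobenzaldehyde; 6 5,7,3′,4′,5′-penta-O-benzyl-(−)-epigallocatechin
Product: 10 hepta-O-benzyl (2S)-4′,7-dihydroxyflavan-(4R→8)-(−)-epigallocatechin, via β-oxido alkyllithium 7 (not isolated), via dilithium 1,3-diolate 8 (not isolated), via flavan-4-ol 9 (not isolated)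
Conditions: (i) n-BuLi (1 equiv), THF, −78 °C, then lithium naphthalenide (2 equiv), −78 °C; (ii) 2, −78 °C; (iii) KOt-Bu, 18-crown-6, −78 to 60 °C; (iv) 6 (excess) in CH2Cl2, then CF3CO2H (excess), −20 to 0 °C
Reagents that add atoms: none
Why: Proposed new method: a one-flask anionic [3+3] annulation followed by cationic arylation, in which O-deprotonation and reductive lithiation of the C–Br bond of 4 give the β-oxido alkyllithium 7 (the O–Li group is too poor a leaving group for β-elimination at −78 °C), the C3 carbanion of 7 adds to the aldehyde carbon of 2 (future C4) to give diolate 8, the C2 alkoxide of 8 then displaces the ortho-fluorine by intramolecular SNAr (O1–C8a) to give the alkoxide of 9, and acidification ionises the C4 carbinol to a benzylic cation that is captured by C8 of 6. The closest known reaction types are the addition of halohydrin-derived β-oxido organolithiums to aldehydes, the alkoxide SNAr cyclisation of 3-(2-fluoroaryl)propan-1-ols to chromans and the acid-mediated C4-arylation of flavan-4-ols by flavan-3-ols, but their merger into one annulation has not been shown. The pyran ring closes by 6-exo attack of the C2 alkoxide on C8a through a Meisenheimer adduct, the only cyclisation open to 8 because the C4 alkoxide could reach the C–F carbon only through a four-membered ring. C2 is not a new centre: its C–O bond is never broken, so the configuration set in step 2 is carried through as 2S, and the C4 carbinol configuration of 8 and 9 is irrelevant because it is erased on ionisation. C4 is set in the last stage by pseudo-axial attack of the arene on the half-chair cation on the face anti to the equatorial C2 aryl group, which should favour the 2,4-trans (4R) isomer as in acid-mediated flavan-4-ol couplings. The step needs C8 rather than C6 or O attack in 6, which the 5,7-dibenzyloxy pattern (the usual 4→8 selectivity) and the reversibility of O-alkylation under acid should secure, and it needs mild ionisation at C4 only, which the 7-benzyloxy group para to the C4-bearing carbon provides.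

**Step 5**
Reactants: 10 hepta-O-benzyl (2S)-4′,7-dihydroxyflavan-(4R→8)-(−)-epigallocatechin
Product: 11 (2S)-4′,7-dihydroxyflavan-(4R→8)-(−)-epigallocatechin (target)
Conditions: H2 (1 atm), Pd(OH)2/C, THF/MeOH, rt
Reagents that add atoms: none
Why: Hydrogenolysis of aryl benzyl ethers over Pearlman's catalyst; the cyclic benzylic C2–O1 ethers and the doubly benzylic C4–H of 4-arylflavans normally survive these conditions, so no stereocentre should be affected.

**Compound list**

1 | 2-fluoro-4-hydroxybenzaldehyde | O=Cc1ccc(O)cc1F | starting material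
2 | 4-(benzyloxy)-2-fluorobenzaldehyde | O=Cc1ccc(OCc2ccccc2)cc1F | intermediate
3 | 2-bromo-1-[4-(benzyloxy)phenyl]ethan-1-one | O=C(CBr)c1ccc(OCc2ccccc2)cc1 | starting material
4 | (R)-2-bromo-1-[4-(benzyloxy)phenyl]ethan-1-ol | BrC[C@H](O)c1ccc(OCc2ccccc2)cc1 | intermediate
5 | (−)-epigallocatechin, (2R,3R)-2-(3,4,5-trihydroxyphenyl)chroman-3,5,7-triol | Oc1cc(O)c2c(c1)O[C@H](c1cc(O)c(O)c(O)c1)[C@H](O)C2 | starting material
6 | (2R,3R)-5,7-bis(benzyloxy)-2-[3,4,5-tris(benzyloxy)phenyl]chroman-3-ol | C(c1ccccc1)Oc1cc(OCc2ccccc2)c2c(c1)O[C@H](c1cc(OCc3ccccc3)c(OCc3ccccc3)c(OCc3ccccc3)c1)[C@H](O)C2 | intermediate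
7 | lithium (S)-1-[4-(benzyloxy)phenyl]-2-lithioethan-1-olate | [Li]C[C@H](O[Li])c1ccc(OCc2ccccc2)cc1 | intermediate
8 | dilithium (1S,3RS)-3-[4-(benzyloxy)-2-fluorophenyl]-1-[4-(benzyloxy)phenyl]propane-1,3-bis(olate) | [Li]OC(C[C@H](O[Li])c1ccc(OCc2ccccc2)cc1)c1ccc(OCc2ccccc2)cc1F | intermediate
9 | (2S,4RS)-7-(benzyloxy)-2-[4-(benzyloxy)phenyl]chroman-4-ol (formed as its alkoxide, protonated on acidification) | OC1c2ccc(OCc3ccccc3)cc2O[C@H](c2ccc(OCc3ccccc3)cc2)C1 | intermediate
10 | (2R,3R)-5,7-bis(benzyloxy)-8-{(2S,4R)-7-(benzyloxy)-2-[4-(benzyloxy)phenyl]chroman-4-yl}-2-[3,4,5-tris(benzyloxy)phenyl]chroman-3-ol | C(c1ccccc1)Oc1ccc([C@@H]2C[C@@H](c3c(OCc5ccccc5)cc(OCc5ccccc5)c4c3O[C@H](c3cc(OCc5ccccc5)c(OCc5ccccc5)c(OCc5ccccc5)c3)[C@H](O)C4)c3ccc(OCc5ccccc5)cc3O2)cc1 | intermediate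
11 | (2R,3R)-8-[(2S,4R)-7-hydroxy-2-(4-hydroxyphenyl)chroman-4-yl]-2-(3,4,5-trihydroxyphenyl)chroman-3,5,7-triol | Oc1ccc([C@@H]2C[C@@H](c3c(O)cc(O)c4c3O[C@H](c3cc(O)c(O)c(O)c3)[C@H](O)C4)c3ccc(O)cc3O2)cc1 | target

**Step count and risks**

Total step count: 5. Longest linear sequence: 3 steps (steps 2, 4 and 5; the same length through steps 1 or 3).

Steps most likely to fail:

1. Step 4 (proposed new method). The organolithium may be lost by β-elimination to the styrene or by epoxide closure before lithiation. The SNAr closure on the electron-rich fluoroarene may be sluggish. Carried-over base may blunt the acid stage, and cation capture may show poor facial or C8/C6 selectivity. The fallback uses known chemistry only; it sets out from 2 and 3 and comes back at 10. A Reformatsky-type aldol of bromoketone 3 with aldehyde 2 (Zn, THF) would give racemic 3-[4-(benzyloxy)-2-fluorophenyl]-1-[4-(benzyloxy)phenyl]-3-hydroxypropan-1-one F1. Noyori asymmetric transfer hydrogenation of the aryl ketone (RuCl[(S,S)-TsDPEN](p-cymene), HCO2H/Et3N) would set the future C2 and give (1S,3RS)-3-[4-(benzyloxy)-2-fluorophenyl]-1-[4-(benzyloxy)phenyl]propane-1,3-diol F2. KOt-Bu in THF at 60 °C would close the pyran ring by SNAr to flavan-4-ol 9, now isolated. Flavan-4-ol 9 would then be condensed with 6 under CF3CO2H or TMSOTf in CH2Cl2 at low temperature to give 10.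

2. Step 3. The pyrogallol ring may oxidise in air under basic conditions, and over-alkylation at O3 or C-benzylation may occur. The fallback sets out from 5 and comes back at 11. Unprotected 5, which dissolves in THF, would replace 6 as the arene in the last stage of step 4; acid-mediated condensations of flavan-4-ols with free flavan-3-ols are known and favour C8. This would give (2R,3R)-8-{(2S,4R)-7-(benzyloxy)-2-[4-(benzyloxy)phenyl]chroman-4-yl}-2-(3,4,5-trihydroxyphenyl)chroman-3,5,7-triol F3. Hydrogenolysis of its two benzyl ethers (H2, Pd(OH)2/C) would give 11.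

3. Step 5. Debenzylation of a hepta-ether may stall, the benzylic C2–O1 bonds of the two pyran rings may be hydrogenolysed, and the product may oxidise in air. The fallback sets out from 10 and comes back at 11. It replaces reductive cleavage by heterolytic cleavage: BCl3 with pentamethylbenzene as cation scavenger in CH2Cl2 at −78 °C removes aryl benzyl ethers without any hydrogenolysis pathway for the pyran C–O bonds. It makes no new compound.

**Further compounds**

F1 | step 4 | 3-[4-(benzyloxy)-2-fluorophenyl]-1-[4-(benzyloxy)phenyl]-3-hydroxypropan-1-one (racemic) | O=C(CC(O)c1ccc(OCc2ccccc2)cc1F)c1ccc(OCc2ccccc2)cc1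
F2 | step 4 | (1S,3RS)-3-[4-(benzyloxy)-2-fluorophenyl]-1-[4-(benzyloxy)phenyl]propane-1,3-diol | OC(C[C@H](O)c1ccc(OCc2ccccc2)cc1)c1ccc(OCc2ccccc2)cc1F
F3 | step 3 | (2R,3R)-8-{(2S,4R)-7-(benzyloxy)-2-[4-(benzyloxy)phenyl]chroman-4-yl}-2-(3,4,5-trihydroxyphenyl)chroman-3,5,7-triol | C(c1ccccc1)Oc1ccc([C@@H]2C[C@@H](c3c(O)cc(O)c4c3O[C@H](c3cc(O)c(O)c(O)c3)[C@H](O)C4)c3ccc(OCc5ccccc5)cc3O2)cc1
F0 | step 5 | none | none
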